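The central six-membered ring, a fully substituted 1,4-quinone carrying oxygen on C1, C3, C4 and C6 and the two 4-hydroxyphenyl rings on C2 and C5, is cut into the four carbons of a squarate and a two-carbon 1-aryl-2-methoxyvinyl unit. Heating a 4-hydroxy-4-vinylcyclobutenone opens the four-membered ring to a dienylketene that closes to this ring in one operation, every substituent already in place and no stereocentre to control. The precursor is a 2-aryl-3-methoxycyclobutenone whose carbinol carbon bears the arylated methoxyvinyl group. The two (2Z,4S,5S)-epoxyhexenoyl chains, from Sharpless epoxidation and Still–Gennari olefination, are attached last to the quinone hydroxyls.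

Key step: step 5

Assumption: the target is read as atromentin esterified on both quinone hydroxyls by the same (2Z,4S,5S)-4,5-epoxyhex-2-enoic acid, and (E)-but-2-en-1-ol of high geometric purity is used, since any minor side-chain enantiomer would surface as a diastereomeric bis-ester.

Step 1
Reactants: 1 dimethyl squarate; 2 (4-bromophenoxy)(tert-butyl)dimethylsilane
Product: 6 3-[4-(tert-butyldimethylsilyloxy)phenyl]-4-methoxycyclobut-3-ene-1,2-dione, via aryllithium 3 (not isolated), via lithium alkoxide adduct 4 (not isolated), via tertiary trifluoroacetate 5 (not isolated)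
Conditions: 2, n-BuLi, THF, −78 °C; cannulated into 1, THF, −78 °C; (CF3CO)2O, −78 °C; aq. NaHCO3 work-up
Reagents that add atoms: water, O
Why: Bromine–lithium exchange gives an aryllithium that adds 1,2 to one squarate carbonyl, trifluoroacetylation of the tertiary alkoxide lets the vinylogous methoxy group expel trifluoroacetate, and hydrolysis of the resulting oxocarbenium ion on work-up releases methanol and unveils the second carbonyl (organolithium addition to a squaric ester with anhydride-triggered transposition).

Step 2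
Reactants: 7 4-(tert-butyldimethylsilyloxy)benzaldehyde; 8 (methoxymethyl)triphenylphosphonium chloride
Product: 10 tert-butyl[4-(2-methoxyethenyl)phenoxy]dimethylsilane (E/Z mixture), via phosphorus ylide 9 (not isolated)
Conditions: 8, KOt-Bu, THF, 0 °C; then 7, 0 °C to rt
Reagents that add atoms: none
Why: Wittig methoxymethylenation of a non-enolisable aryl aldehyde is reliable, and the alkene geometry is irrelevant because it is erased in step 3.

Step 3
Reactants: 10 tert-butyl[4-(2-methoxyethenyl)phenoxy]dimethylsilane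
Product: 12 (Z)-[4-(1-bromo-2-methoxyethenyl)phenoxy](tert-butyl)dimethylsilane (Br cis to OMe), via dibromide 11 (not isolated)
Conditions: Br2 (1.0 equiv), CH2Cl2, −78 °C; then i-Pr2NEt, −78 °C to rt; neutral alumina
Reagents that add atoms: bromine, BrBr
Why: The enol ether adds bromine far faster than the arene, and amine-induced dehydrobromination loses the oxygen-activated α-bromo ether bromide together with the benzylic hydrogen, so bromine stays on the aryl-bearing carbon, expected mainly cis to methoxy as in the known preparation of cis-2-alkoxyvinyl bromides (bromination–dehydrobromination of an enol ether).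

Step 4
Reactants: 12 (Z)-[4-(1-bromo-2-methoxyethenyl)phenoxy](tert-butyl)dimethylsilane; 6 3-[4-(tert-butyldimethylsilyloxy)phenyl]-4-methoxycyclobut-3-ene-1,2-dione
Product: 15 4-hydroxy-3-methoxy-2-[4-(tert-butyldimethylsilyloxy)phenyl]-4-{(Z)-1-[4-(tert-butyldimethylsilyloxy)phenyl]-2-methoxyethenyl}cyclobut-2-en-1-one (racemic), via vinyllithium 13 (not isolated), via lithium alkoxide 14 (not isolated)
Conditions: 12, t-BuLi (2.0 equiv), THF, −78 °C; then 6, THF, −78 °C; aq. NH4Cl at −78 °C; crude 15 kept cold and used directly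
Reagents that add atoms: none
Why: Bromine–lithium exchange with retention gives a vinyllithium held by the cis methoxy oxygen (which also disfavours anti β-elimination), and it adds 1,2 to the carbonyl of 6 next to C–OMe because the other carbonyl is deactivated as part of the vinylogous ester MeO–C=C–C=O; the new carbinol centre is racemic and disappears in step 5.

Step 5
Reactants: 15 4-hydroxy-3-methoxy-2-aryl-4-(1-aryl-2-methoxyethenyl)cyclobut-2-en-1-one (aryl = 4-(tert-butyldimethylsilyloxy)phenyl)
Product: 19 2,5-bis[4-(tert-butyldimethylsilyloxy)phenyl]-3,6-dimethoxy-1,4-benzoquinone, via dienylketene 16 (not isolated), via cyclohexadienone 17 (not isolated), via hydroquinone 18 (not isolated)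
Conditions: degassed toluene, 110 °C, Ar; then Ag2O, MgSO4, rt
Reagents that add atoms: none
Why: Thermal conrotatory 4π electrocyclic opening of 15 breaks the bond between the ketone carbon and the carbinol carbon and gives dienylketene 16 with the arylated methoxyvinyl group turned inward; the ketene carbon then bonds to the CH(OMe) terminus to give cyclohexadienone 17, which enolises to hydroquinone 18, and Ag2O removes two hydrogens to give quinone 19. The closest known reaction type is the Moore rearrangement of 4-alkenyl-4-hydroxycyclobutenones to hydroquinones and quinones. The central six-membered ring is closed by a thermally allowed disrotatory 6π electrocyclisation, driven by release of four-ring strain and by aromatisation. No stereocentre is created, because the racemic carbinol carbon becomes sp2 and the transient CH(OMe) centre of 17 is lost on enolisation, so the vinyl geometry is also irrelevant. The step needs inward rotation of the vinyl group, and the donor hydroxyl on the same carbon secures this through its strong preference for outward rotation. The alternating OH, aryl, OMe order around the ring, with the aryl groups para, follows from the squarate substitution pattern and the regiochemistry of step 4.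

Step 6
Reactants: 19 2,5-bis[4-(tert-butyldimethylsilyloxy)phenyl]-3,6-dimethoxy-1,4-benzoquinone
Product: 21 2,5-bis[4-(tert-butyldimethylsilyloxy)phenyl]-3,6-dihydroxy-1,4-benzoquinone (4′,4″-di-O-TBS-atromentin), via bis(dichloroboryl) quinonate 20 (not isolated)
Conditions: BCl3 (3 equiv), CH2Cl2, −78 to −20 °C; cold aq. work-up
Reagents that add atoms: none
Why: Lewis-acid dealkylation: BCl3 chelates each quinone carbonyl with the neighbouring methoxy oxygen and chloride removes the methyl group by SN2, which should be fast for these vinylogous methyl esters while the unchelated aryl silyl ethers persist at low temperature; the O–B bonds hydrolyse on work-up.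

Step 7
Reactants: 22 (E)-but-2-en-1-ol
Product: 23 (2S,3S)-2,3-epoxybutan-1-ol
Conditions: Ti(OiPr)4 (cat.), L-(+)-diethyl tartrate (cat.), t-BuOOH, 4 Å MS, CH2Cl2, −20 °C; non-aqueous work-up, distillation
Reagents that add atoms: tert-butyl hydroperoxide, CC(C)(C)OO
Why: Sharpless asymmetric epoxidation: the trans relationship comes from the E alkene and the titanium L-(+)-tartrate complex delivers oxygen to the face that gives the (2S,3S) epoxide.

Step 8
Reactants: 23 (2S,3S)-2,3-epoxybutan-1-ol
Product: 24 (2R,3S)-2,3-epoxybutanal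
Conditions: Dess–Martin periodinane, NaHCO3, CH2Cl2, 0 °C; filtered through a short pad, solution used at once
Reagents that add atoms: none
Why: Buffered Dess–Martin oxidation stops at the aldehyde without touching the epoxide or its α-centre; the descriptor at C2 changes from S to R only through the change in CIP priorities.

Step 9
Reactants: 24 (2R,3S)-2,3-epoxybutanal; 25 methyl bis(2,2,2-trifluoroethyl)phosphonoacetate
Product: 27 methyl (2Z,4S,5S)-4,5-epoxyhex-2-enoate, via potassium phosphonate anion 26 (not isolated)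
Conditions: 25, KN(SiMe3)2, 18-crown-6, THF, −78 °C; then 24, −78 °C
Reagents that add atoms: none
Why: Still–Gennari olefination: the electron-poor trifluoroethyl phosphonate under dissociating conditions eliminates faster than the adducts equilibrate, which should give the Z-enoate, and the epoxide centres are untouched at −78 °C.

Step 10
Reactants: 27 methyl (2Z,4S,5S)-4,5-epoxyhex-2-enoate
Product: 29 (2Z,4S,5S)-4,5-epoxyhex-2-enoic acid, via lithium carboxylate 28 (not isolated)
Conditions: LiOH (1.05 equiv), THF/H2O, 0 °C; cold NaH2PO4/H3PO4 buffer to pH 4, EtOAc extraction, solution dried and used at once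
Reagents that add atoms: lithium hydroxide, [Li+].[OH-]
Why: Saponification at 0 °C leaves the epoxide and the Z geometry alone, and buffered cold acidification with immediate use limits acid-promoted attack of the carboxyl group on the epoxide.

Step 11
Reactants: 21 2,5-bis[4-(tert-butyldimethylsilyloxy)phenyl]-3,6-dihydroxy-1,4-benzoquinone; 29 (2Z,4S,5S)-4,5-epoxyhex-2-enoic acid
Product: 31 2,5-bis[4-(tert-butyldimethylsilyloxy)phenyl]-3,6-dioxocyclohexa-1,4-diene-1,4-diyl bis[(2Z,4S,5S)-4,5-epoxyhex-2-enoate], via acid chloride 30 (not isolated)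
Conditions: 29 (2.4 equiv), 1-chloro-N,N,2-trimethylprop-1-en-1-amine (2.3 equiv), CH2Cl2, 0 °C; then 21, i-Pr2NEt, CH2Cl2, −40 to 0 °C
Reagents that add atoms: none
Why: The chloroenamine makes the acid chloride without liberating HCl and is used in deficit so none is left to chlorinate the quinone, and O-acylation of the quinonate dianion with a hindered non-nucleophilic amine avoids the conjugate addition–elimination by which nucleophilic acyl-transfer catalysts isomerise Z-enoates.

Step 12
Reactants: 31 bis-silyl ether of the target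
Product: 32 CNP0407724.1, 2,5-bis(4-hydroxyphenyl)-3,6-dioxocyclohexa-1,4-diene-1,4-diyl bis[(2Z,4S,5S)-4,5-epoxyhex-2-enoate]
Conditions: Bu4NF, AcOH (1:1), THF, 0 °C
Reagents that add atoms: none
Why: Fluoride cleaves aryl silyl ethers quickly through Si–F bond formation, and the acetic acid buffer keeps the medium from becoming basic enough to cleave the acyloxyquinone esters or acidic enough to open the epoxides.

Compound list
1 | dimethyl squarate | COC1=C(OC)C(=O)C1=O | starting material
2 | (4-bromophenoxy)(tert-butyl)dimethylsilane | CC(C)(C)[Si](C)(C)Oc1ccc(Br)cc1 | starting material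
3 | [4-(tert-butyldimethylsilyloxy)phenyl]lithium | [Li]c1ccc(O[Si](C)(C)C(C)(C)C)cc1 | intermediate
4 | lithium 1-[4-(tert-butyldimethylsilyloxy)phenyl]-2,3-dimethoxy-4-oxocyclobut-2-en-1-olate | [Li]OC1(c2ccc(O[Si](C)(C)C(C)(C)C)cc2)C(OC)=C(OC)C1=O | intermediate
5 | 1-[4-(tert-butyldimethylsilyloxy)phenyl]-2,3-dimethoxy-4-oxocyclobut-2-en-1-yl trifluoroacetate | COC1=C(OC)C(OC(=O)C(F)(F)F)(c2ccc(O[Si](C)(C)C(C)(C)C)cc2)C1=O | intermediate
6 | 3-[4-(tert-butyldimethylsilyloxy)phenyl]-4-methoxycyclobut-3-ene-1,2-dione | COC1=C(c2ccc(O[Si](C)(C)C(C)(C)C)cc2)C(=O)C1=O | intermediate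
7 | 4-(tert-butyldimethylsilyloxy)benzaldehyde | CC(C)(C)[Si](C)(C)Oc1ccc(C=O)cc1 | starting material
8 | (methoxymethyl)triphenylphosphonium chloride | COC[P+](c1ccccc1)(c1ccccc1)c1ccccc1.[Cl-] | starting material
9 | (methoxymethylene)triphenylphosphorane | COC=P(c1ccccc1)(c1ccccc1)c1ccccc1 | intermediate
10 | tert-butyl[4-(2-methoxyethenyl)phenoxy]dimethylsilane (E/Z mixture) | COC=Cc1ccc(O[Si](C)(C)C(C)(C)C)cc1 | intermediate
11 | tert-butyl[4-(1,2-dibromo-2-methoxyethyl)phenoxy]dimethylsilane (diastereomer mixture) | COC(Br)C(Br)c1ccc(O[Si](C)(C)C(C)(C)C)cc1 | intermediate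
12 | (Z)-[4-(1-bromo-2-methoxyethenyl)phenoxy](tert-butyl)dimethylsilane | CO/C=C(\Br)c1ccc(O[Si](C)(C)C(C)(C)C)cc1 | intermediate
13 | {1-[4-(tert-butyldimethylsilyloxy)phenyl]-2-methoxyethenyl}lithium (Li cis to OMe) | CO/C=C(\[Li])c1ccc(O[Si](C)(C)C(C)(C)C)cc1 | intermediate
14 | lithium alkoxide of 15 | CO/C=C(/c1ccc(O[Si](C)(C)C(C)(C)C)cc1)C1(O[Li])C(OC)=C(c2ccc(O[Si](C)(C)C(C)(C)C)cc2)C1=O | intermediate
15 | 4-hydroxy-3-methoxy-2-[4-(tert-butyldimethylsilyloxy)phenyl]-4-{(Z)-1-[4-(tert-butyldimethylsilyloxy)phenyl]-2-methoxyethenyl}cyclobut-2-en-1-one (racemic) | CO/C=C(/c1ccc(O[Si](C)(C)C(C)(C)C)cc1)C1(O)C(OC)=C(c2ccc(O[Si](C)(C)C(C)(C)C)cc2)C1=O | intermediate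
16 | 2,5-diaryl-4-hydroxy-3,6-dimethoxyhexa-1,3,5-trien-1-one (dienylketene, vinyl cis to the ketenyl carbon; aryl = 4-(tert-butyldimethylsilyloxy)phenyl) | O=C=C(c1ccc(O[Si](C)(C)C(C)(C)C)cc1)/C(OC)=C(O)\C(c1ccc(O[Si](C)(C)C(C)(C)C)cc1)=C/OC | intermediate
17 | 2,5-diaryl-4-hydroxy-3,6-dimethoxycyclohexa-2,4-dien-1-one (racemic; aryl as in 16) | COC1C(=O)C(c2ccc(O[Si](C)(C)C(C)(C)C)cc2)=C(OC)C(O)=C1c1ccc(O[Si](C)(C)C(C)(C)C)cc1 | intermediate
18 | 2,5-bis[4-(tert-butyldimethylsilyloxy)phenyl]-3,6-dimethoxybenzene-1,4-diol | COc1c(O)c(-c2ccc(O[Si](C)(C)C(C)(C)C)cc2)c(OC)c(O)c1-c1ccc(O[Si](C)(C)C(C)(C)C)cc1 | intermediate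
19 | 2,5-bis[4-(tert-butyldimethylsilyloxy)phenyl]-3,6-dimethoxy-1,4-benzoquinone | COC1=C(c2ccc(O[Si](C)(C)C(C)(C)C)cc2)C(=O)C(OC)=C(c2ccc(O[Si](C)(C)C(C)(C)C)cc2)C1=O | intermediate
20 | 2,5-bis[4-(tert-butyldimethylsilyloxy)phenyl]-3,6-bis(dichloroboryloxy)-1,4-benzoquinone | ClB(Cl)OC1=C(c2ccc(O[Si](C)(C)C(C)(C)C)cc2)C(=O)C(OB(Cl)Cl)=C(c2ccc(O[Si](C)(C)C(C)(C)C)cc2)C1=O | intermediate
21 | 2,5-bis[4-(tert-butyldimethylsilyloxy)phenyl]-3,6-dihydroxy-1,4-benzoquinone | OC1=C(c2ccc(O[Si](C)(C)C(C)(C)C)cc2)C(=O)C(O)=C(c2ccc(O[Si](C)(C)C(C)(C)C)cc2)C1=O | intermediate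
22 | (E)-but-2-en-1-ol | C/C=C/CO | starting material
23 | (2S,3S)-2,3-epoxybutan-1-ol | C[C@@H]1O[C@H]1CO | intermediate
24 | (2R,3S)-2,3-epoxybutanal | C[C@@H]1O[C@H]1C=O | intermediate
25 | methyl bis(2,2,2-trifluoroethyl)phosphonoacetate | COC(=O)CP(=O)(OCC(F)(F)F)OCC(F)(F)F | starting material
26 | potassium salt of the carbanion of 25 | [K+].COC(=O)[CH-]P(=O)(OCC(F)(F)F)OCC(F)(F)F | intermediate
27 | methyl (2Z,4S,5S)-4,5-epoxyhex-2-enoate | C[C@@H]1O[C@H]1/C=C\C(=O)OC | intermediate
28 | lithium (2Z,4S,5S)-4,5-epoxyhex-2-enoate | C[C@@H]1O[C@H]1/C=C\C(=O)[O-].[Li+] | intermediate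
29 | (2Z,4S,5S)-4,5-epoxyhex-2-enoic acid | C[C@@H]1O[C@H]1/C=C\C(=O)O | intermediate
30 | (2Z,4S,5S)-4,5-epoxyhex-2-enoyl chloride | C[C@@H]1O[C@H]1/C=C\C(Cl)=O | intermediate
31 | 2,5-bis[4-(tert-butyldimethylsilyloxy)phenyl]-3,6-dioxocyclohexa-1,4-diene-1,4-diyl bis[(2Z,4S,5S)-4,5-epoxyhex-2-enoate] | C[C@@H]1O[C@H]1/C=C\C(=O)OC1=C(c2ccc(O[Si](C)(C)C(C)(C)C)cc2)C(=O)C(OC(=O)/C=C\[C@@H]2O[C@H]2C)=C(c2ccc(O[Si](C)(C)C(C)(C)C)cc2)C1=O | intermediate
32 | CNP0407724.1 | C[C@@H]1O[C@H]1/C=C\C(=O)OC1=C(c2ccc(O)cc2)C(=O)C(OC(=O)/C=C\[C@@H]2O[C@H]2C)=C(c2ccc(O)cc2)C1=O | target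

Total step count: 12. Longest linear sequence: 7 steps (steps 2, 3, 4, 5, 6, 11 and 12, from aldehyde 7).

Steps most likely to fail

Step 11. The weakly nucleophilic quinonate may acylate only once, or the Z geometry may erode and the epoxide be opened by chloride while the acid chloride waits. The fallback moves the acylation to ordinary phenols and forms the quinone afterwards. It sets out from hydroquinone 18, isolated under argon by stopping step 5 before the Ag2O treatment. Its two phenolic hydroxyls are deprotonated with LiN(SiMe3)2 in THF at −78 °C and acylated with acid chloride 30 to give the 2,5-diaryl-3,6-dimethoxy-1,4-phenylene bis(epoxyhexenoate) F1. Oxidative demethylation of the para-dimethoxy unit with (NH4)2Ce(NO3)6 in MeCN/H2O at 0 °C then places the quinone carbonyls on the former methoxy carbons. By the symmetry of the ring this is compound 31, where the route is rejoined.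

Step 10. The free acid may lactonise by attack of its carboxyl group on the epoxide during acidification or concentration. The fallback never forms the free acid and makes no compound outside the list (F0). It sets out from ester 27, which is hydrolysed with exactly one equivalent of LiOH and freeze-dried to lithium carboxylate 28. The dry salt is treated with oxalyl chloride in CH2Cl2 at 0 °C, which gives only LiCl, CO and CO2 and no HCl. It rejoins the route at acid chloride 30.

Step 6. The aryl silyl ethers may be lost, or the methyl cleavage may stay incomplete, under the Lewis acid. The fallback sets out from quinone 19. Aqueous NaOH in MeOH/THF at rt hydrolyses both vinylogous esters and both silyl ethers, and acidification gives atromentin F2. Excess TBSCl with imidazole in DMF gives tetrakis-silyl atromentin F3. Its two quinonyl O–Si bonds are vinylogous silyl esters and should hydrolyse during a mildly acidic aqueous methanolic work-up while the aryl silyl ethers stay. This returns to compound 21.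

Further compounds
F1 | step 11 | 2,5-bis[4-(tert-butyldimethylsilyloxy)phenyl]-3,6-dimethoxy-1,4-phenylene bis[(2Z,4S,5S)-4,5-epoxyhex-2-enoate] | C[C@@H]1O[C@H]1/C=C\C(=O)Oc1c(-c2ccc(O[Si](C)(C)C(C)(C)C)cc2)c(OC)c(OC(=O)/C=C\[C@@H]2O[C@H]2C)c(-c2ccc(O[Si](C)(C)C(C)(C)C)cc2)c1OC
F0 | step 10 | none | none
F2 | step 6 | atromentin, 2,5-dihydroxy-3,6-bis(4-hydroxyphenyl)-1,4-benzoquinone | OC1=C(c2ccc(O)cc2)C(=O)C(O)=C(c2ccc(O)cc2)C1=O
F3 | step 6 | 2,5-bis(tert-butyldimethylsilyloxy)-3,6-bis[4-(tert-butyldimethylsilyloxy)phenyl]-1,4-benzoquinone | CC(C)(C)[Si](C)(C)OC1=C(c2ccc(O[Si](C)(C)C(C)(C)C)cc2)C(=O)C(O[Si](C)(C)C(C)(C)C)=C(c2ccc(O[Si](C)(C)C(C)(C)C)cc2)C1=O
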